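**Plan**
- Retrosynthesis: cut the C19–O angelate and the C12–C13 bond; take C11–C12 off C9 by a retro-[3,3] shift to a Δ8-7β-ol; then open ring A at C1–C2 and C4–C5 in one operation.
- Enabling feature: in ring A, C1 and C5 both hang on quaternary C10, and C2 and C4 flank C3. A ring B dienone with C1 as CH2I and C5 as β-carbon of the C7 enone is a 1,3-dielectrophile that pairs with a 3-oxo-C19-ester unit (C2/C4 1,3-dinucleophile).
- Forward: ring B first (cyclohexadienone from a catalytic asymmetric Diels–Alder adduct), then ring A by a [3+3] Michael–alkylation annulation, then C3 deoxygenation, C7 ketone → 7β-ol → Johnson–Claisen (C11–C12 on C9, Δ7), then the side chain by Negishi coupling.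
- Stereochemistry: C10 from the catalyst; C5 and C4 relayed from C10 in the annulation; C7 from the ring by Luche reduction and C9 from C7 by suprafacial rearrangement; the 13Z and angelate geometries are brought in stereospecifically.
- Helpers and their removal: C3 ketone (steps 7–9), C7 ketone (steps 10–11), iodide at C1 (lost in the annulation), ester level at C19 (step 12).

Key step: step 6

Numbering: labdane numbers are used for the decalin (C17 = methyl on C8, C18 = 4α-methyl, C19 = 4β carbon, C20 = 10β-methyl, C11–C16 = side chain).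
Assumption: in step 1 the antipode of the trivalent chromium catalyst (salen)CrSbF6 [salen = dianion of N,N′-bis(3,5-di-tert-butylsalicylidene)-trans-cyclohexane-1,2-diamine] that gives the (1R) adduct is used; the C6 epimers of 9 and the C3 configuration of 15 are immaterial because both centers are erased later.

Step 1
Reactants: 1 (E)-3-(tert-butyldimethylsilyloxy)-N,N-dimethylbuta-1,3-dien-1-amine; 2 methacrolein
Product: 3 (1R,2S)-4-(tert-butyldimethylsilyloxy)-2-(dimethylamino)-1-methylcyclohex-3-ene-1-carbaldehyde
Conditions: (salen)CrSbF6 (5 mol %), 4 Å MS, CH2Cl2, −40 °C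
Reagents that add atoms: none
Why: Catalytic enantioselective Diels–Alder reaction of a 1-amino-3-siloxy diene with an α-substituted acrolein, in which the chiral Lewis acid sets the quaternary carbon (later C10), the amino terminus bonds to the α-carbon of the enal and endo approach places the amine cis to the formyl group.

Step 2
Reactants: 3 Diels–Alder adduct
Product: 5 (R)-4-(hydroxymethyl)-4-methylcyclohex-2-en-1-one, via amino alcohol 4 (not isolated)
Conditions: LiAlH4, Et2O, −78 → 0 °C; then aq. HF, MeCN, 0 → 25 °C
Reagents that add atoms: none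
Why: Hydride reduction of the aldehyde, then acid hydrolysis of the silyl enol ether with β-elimination of dimethylamine, should give the 4,4-disubstituted cyclohexenone without touching the quaternary stereocenter.

Step 3
Reactants: 5 hydroxymethyl enone
Product: 7 (R)-4-(iodomethyl)-4-methylcyclohex-2-en-1-one, via neopentyl triflate 6 (not isolated)
Conditions: Tf2O, 2,6-lutidine, CH2Cl2, −78 °C; then NaI, DMF, 25 → 40 °C
Reagents that add atoms: sodium iodide, [Na+].[I-]
Why: O-Triflation followed by Finkelstein-type SN2 displacement works at a neopentyl carbon because the triflate is reactive enough and can neither ionise nor eliminate, and it installs the soft leaving group wanted in step 6.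

Step 4
Reactants: 7 iodomethyl enone
Product: 9 (4R)-4-(iodomethyl)-4,6-dimethylcyclohex-2-en-1-one (C6 epimers), via lithium dienolate 8 (not isolated)
Conditions: LiN(i-Pr)2, THF, −78 °C; then MeI, −78 → −20 °C
Reagents that add atoms: iodomethane, CI
Why: Kinetic α′-deprotonation of the enone gives the cross-conjugated dienolate, which is C-methylated at the future C8 (enolate alkylation); the new center is erased in step 5.

Step 5
Reactants: 9 methylated enone
Product: 11 (S)-4-(iodomethyl)-2,4-dimethylcyclohexa-2,5-dien-1-one, via trimethylsilyl dienol ether 10 (not isolated)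
Conditions: Me3SiOTf, Et3N, CH2Cl2, 0 °C; then Pd(OAc)2 (1.05 equiv), MeCN, 25 °C
Reagents that add atoms: none
Why: Saegusa–Ito oxidation, in which soft enolisation can only run toward C8 (C10 is quaternary) and palladation with β-hydride elimination toward C9 gives the cross-conjugated dienone.

Step 6
Reactants: 11 dienone; 12 methyl 2-methyl-3-oxobutanoate
Product: 14 methyl 4α,8,10β-trimethyl-3,7-dioxo-5α-decal-8-ene-4β-carboxylate, via Michael adduct 13 (not isolated)
Conditions: t-BuOK (2.1 equiv), t-BuOH–THF, 0 → 45 °C
Reagents that add atoms: none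
Why: Proposed new method: the potassium enolate of 12 adds reversibly through C4 to C5, the β-carbon of the unsubstituted enone arm of 11 (Michael addition), and the methyl ketone enolate (C2) of adduct 13 then displaces iodide at the neopentyl C1 irreversibly, a formal [3+3] annulation whose closest known relatives are base-mediated Michael–alkylation annulations of β-keto esters (Michael-initiated ring closure) and the two-fold Michael addition of 1,3-dicarbonyl compounds to cross-conjugated dienones. Ring A closes by 6-(enolendo)-exo-tet alkylation, for which the exocyclic C1–I bond can align freely. C5 is set by addition on the face of ring B opposite the iodomethyl group; because the Michael step is reversible, the ring closure is product-determining, and for the trans-fused product it runs through a chair with C1 and C4 both equatorial on ring B. C4 is set in the same transition state, where the planar ester takes the axial position syn to the C10 methyl and the C4 methyl stays equatorial (the alternative costs a methyl/methyl 1,3-diaxial contact). The step needs regioselectivity for C5 over C9 (the C8 methyl makes that arm the poorer acceptor), C- over O-alkylation (soft iodide), and alkylation in preference to the reversible second Michael addition at C9; tert-butoxide is chosen to avoid retro-Claisen cleavage of the non-enolisable β-keto ester.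

Step 7
Reactants: 14 diketo ester
Product: 15 methyl 3β-hydroxy-4α,8,10β-trimethyl-7-oxo-5α-decal-8-ene-4β-carboxylate
Conditions: NaBH4 (0.3 equiv), MeOH–CH2Cl2, −40 °C
Reagents that add atoms: none
Why: Borohydride without a cerium salt reduces the saturated C3 ketone faster than the conjugated, α-methylated C7 enone (chemoselective ketone reduction), with axial hydride delivery from the α face.

Step 8
Reactants: 15 hydroxy enone ester
Product: 16 3β-O-(imidazol-1-ylthiocarbonyl) derivative of 15
Conditions: 1,1′-thiocarbonyldiimidazole, DMAP, ClCH2CH2Cl, 80 °C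
Reagents that add atoms: 1,1′-thiocarbonyldiimidazole, S=C(n1ccnc1)n1ccnc1
Why: Thioacylation of the hindered secondary alcohol under neutral conditions (no alkoxide, so no retro-aldol) prepares the Barton–McCombie deoxygenation.

Step 9
Reactants: 16 imidazolyl thiocarbonate
Product: 17 methyl 4α,8,10β-trimethyl-7-oxo-5α-decal-8-ene-4β-carboxylate
Conditions: Bu3SnH (slow addition), AIBN (cat.), toluene, 100 °C
Reagents that add atoms: none
Why: Barton–McCombie deoxygenation, in which the stannyl radical adds to the thiocarbonyl group and the secondary C3 radical is reduced by the stannane, with the enone tolerated at low stannane concentration.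

Step 10
Reactants: 17 enone ester
Product: 18 methyl 7β-hydroxy-4α,8,10β-trimethyl-5α-decal-8-ene-4β-carboxylate
Conditions: NaBH4, CeCl3·7H2O, MeOH, −78 → −20 °C
Reagents that add atoms: none
Why: Luche reduction is 1,2-selective, and axial hydride delivery on the α face (anti to the C20 methyl) should give the pseudo-equatorial 7β-alcohol that the next step needs.

Step 11
Reactants: 18 allylic alcohol
Product: 20 12-ethyl 19-methyl 13,14,15,16-tetranorlabd-7-ene-12,19-dioate, via mixed ketene acetal 19 (not isolated)
Conditions: MeC(OEt)3, EtCO2H (cat.), xylene, 140 °C, EtOH distilled off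
Reagents that add atoms: triethyl orthoacetate, CCOC(C)(OCC)OCC
Why: Johnson–Claisen rearrangement, whose suprafacial [3,3] shift carries the CH2CO2Et group from the 7β-oxygen to the β face of C9 and moves the double bond to C7=C8, as in the Claisen rearrangement of 2-methylcyclohex-2-enols that carry an adjacent quaternary carbon.

Step 12
Reactants: 20 diester
Product: 21 13,14,15,16-tetranorlabd-7-ene-12,19-diol
Conditions: LiAlH4, THF, 0 → 65 °C
Reagents that add atoms: none
Why: LiAlH4 reduces both the ethyl ester and the hindered axial methyl ester to primary alcohols without affecting any stereocenter.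

Step 13
Reactants: 21 diol
Product: 22 12-iodo-13,14,15,16-tetranorlabd-7-en-19-ol
Conditions: PPh3, I2, imidazole, CH2Cl2, 0 °C
Reagents that add atoms: iodine, II
Why: Appel-type iodination proceeds by SN2 displacement and therefore takes the unhindered C12 hydroxyl while the neopentyl, axial C19 hydroxyl is left.

Step 14
Reactants: 22 iodo alcohol; 23 angelic acid [(Z)-2-methylbut-2-enoic acid]
Product: 25 12-iodo-13,14,15,16-tetranorlabd-7-en-19-yl (Z)-2-methylbut-2-enoate, via mixed anhydride 24 (not isolated)
Conditions: 2,4,6-trichlorobenzoyl chloride, Et3N, toluene, 25 °C; then 22, 80 °C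
Reagents that add atoms: none
Why: Yamaguchi-type acylation through the mixed anhydride, run without a nucleophilic amine catalyst, should acylate the C19 hydroxyl without isomerising the angeloyl group to the tigloyl isomer.

Step 15
Reactants: 26 but-2-ynoic acid
Product: 27 (Z)-3-iodobut-2-enoic acid
Conditions: NaI, AcOH, 115 °C
Reagents that add atoms: sodium iodide, [Na+].[I-]
Why: Hydroiodination of the ynoic acid by conjugate addition of iodide and protonation (anti addition) gives the (Z)-β-iodo acid.

Step 16
Reactants: 25 iodo angelate; 27 (Z)-3-iodobut-2-enoic acid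
Product: 30 (13Z)-19-[(Z)-2-methylbut-2-enoyloxy]labda-7,13-dien-15-oic acid, via alkylzinc iodide 28 (not isolated), via sodium iodobutenoate 29 (not isolated)
Conditions: 25, Zn, LiCl, THF, 40 °C; 27, NaH, DMF, 0 °C; then PdCl2(dppf) (5 mol %), THF–DMF, 25 → 45 °C; aq. HCl work-up
Reagents that add atoms: none
Why: Zinc insertion into the primary C–I bond tolerates the ester, and Negishi coupling with the β-iodo enoate (masked as its sodium salt so that it does not protonate the organozinc) proceeds with retention of alkene geometry, which gives the 13Z acid directly.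

**Compound list**
1 | (E)-3-(tert-butyldimethylsilyloxy)-N,N-dimethylbuta-1,3-dien-1-amine | CN(C)/C=C/C(=C)O[Si](C)(C)C(C)(C)C | starting material
2 | methacrolein | CC(=C)C=O | starting material
3 | (1R,2S)-4-(tert-butyldimethylsilyloxy)-2-(dimethylamino)-1-methylcyclohex-3-ene-1-carbaldehyde | O=C[C@]1(C)CCC(O[Si](C)(C)C(C)(C)C)=C[C@@H]1N(C)C | intermediate
4 | [(1R,2S)-4-(tert-butyldimethylsilyloxy)-2-(dimethylamino)-1-methylcyclohex-3-en-1-yl]methanol | OC[C@]1(C)CCC(O[Si](C)(C)C(C)(C)C)=C[C@@H]1N(C)C | intermediate (not isolated)
5 | (R)-4-(hydroxymethyl)-4-methylcyclohex-2-en-1-one | O=C1C=C[C@](C)(CO)CC1 | intermediate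
6 | [(R)-1-methyl-4-oxocyclohex-2-en-1-yl]methyl trifluoromethanesulfonate | O=C1C=C[C@](C)(COS(=O)(=O)C(F)(F)F)CC1 | intermediate (not isolated)
7 | (R)-4-(iodomethyl)-4-methylcyclohex-2-en-1-one | O=C1C=C[C@](C)(CI)CC1 | intermediate
8 | lithium (4R)-4-(iodomethyl)-4-methylcyclohexa-1,5-dien-1-olate | [Li]OC1=CC[C@@](C)(CI)C=C1 | intermediate (not isolated)
9 | (4R)-4-(iodomethyl)-4,6-dimethylcyclohex-2-en-1-one (C6 epimers) | CC1C[C@@](C)(CI)C=CC1=O | intermediate
10 | [(4R)-4-(iodomethyl)-2,4-dimethylcyclohexa-1,5-dien-1-yl]oxytrimethylsilane | CC1=C(O[Si](C)(C)C)C=C[C@](C)(CI)C1 | intermediate (not isolated)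
11 | (S)-4-(iodomethyl)-2,4-dimethylcyclohexa-2,5-dien-1-one | CC1=C[C@@](C)(CI)C=CC1=O | intermediate
12 | methyl 2-methyl-3-oxobutanoate | CC(=O)C(C)C(=O)OC | starting material
13 | Michael adduct: ring B enone carrying at C5 (β face, trans to CH2I) the C4 unit C(CH3)(CO2Me)(COCH3) | COC(=O)[C@@](C)(C(C)=O)[C@@H]1CC(=O)C(C)=C[C@@]1(C)CI | intermediate (not isolated)
14 | methyl 4α,8,10β-trimethyl-3,7-dioxo-5α-decal-8-ene-4β-carboxylate | COC(=O)[C@@]1(C)C(=O)CC[C@]2(C)C=C(C)C(=O)C[C@@H]12 | intermediate
15 | methyl 3β-hydroxy-4α,8,10β-trimethyl-7-oxo-5α-decal-8-ene-4β-carboxylate | COC(=O)[C@@]1(C)[C@@H](O)CC[C@]2(C)C=C(C)C(=O)C[C@@H]12 | intermediate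
16 | 3β-O-(imidazol-1-ylthiocarbonyl) derivative of 15 | COC(=O)[C@@]1(C)[C@@H](OC(=S)n3ccnc3)CC[C@]2(C)C=C(C)C(=O)C[C@@H]12 | intermediate
17 | methyl 4α,8,10β-trimethyl-7-oxo-5α-decal-8-ene-4β-carboxylate | COC(=O)[C@@]1(C)CCC[C@]2(C)C=C(C)C(=O)C[C@@H]12 | intermediate
18 | methyl 7β-hydroxy-4α,8,10β-trimethyl-5α-decal-8-ene-4β-carboxylate | COC(=O)[C@@]1(C)CCC[C@]2(C)C=C(C)[C@@H](O)C[C@@H]12 | intermediate
19 | 7β-O-(1-ethoxyvinyl) ether of 18 | COC(=O)[C@@]1(C)CCC[C@]2(C)C=C(C)[C@@H](OC(=C)OCC)C[C@@H]12 | intermediate (not isolated)
20 | 12-ethyl 19-methyl 13,14,15,16-tetranorlabd-7-ene-12,19-dioate | COC(=O)[C@@]1(C)CCC[C@]2(C)[C@@H](CC(=O)OCC)C(C)=CC[C@@H]12 | intermediate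
21 | 13,14,15,16-tetranorlabd-7-ene-12,19-diol | OC[C@@]1(C)CCC[C@]2(C)[C@@H](CCO)C(C)=CC[C@@H]12 | intermediate
22 | 12-iodo-13,14,15,16-tetranorlabd-7-en-19-ol | OC[C@@]1(C)CCC[C@]2(C)[C@@H](CCI)C(C)=CC[C@@H]12 | intermediate
23 | angelic acid, (Z)-2-methylbut-2-enoic acid | C/C=C(/C)C(=O)O | starting material
24 | (Z)-2-methylbut-2-enoic 2,4,6-trichlorobenzoic anhydride | C/C=C(/C)C(=O)OC(=O)c1c(Cl)cc(Cl)cc1Cl | intermediate (not isolated)
25 | 12-iodo-13,14,15,16-tetranorlabd-7-en-19-yl (Z)-2-methylbut-2-enoate | C/C=C(/C)C(=O)OC[C@@]1(C)CCC[C@]2(C)[C@@H](CCI)C(C)=CC[C@@H]12 | intermediate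
26 | but-2-ynoic acid | CC#CC(=O)O | starting material
27 | (Z)-3-iodobut-2-enoic acid | C/C(I)=C/C(=O)O | intermediate
28 | alkylzinc iodide from 25 (C12–ZnI) | C/C=C(/C)C(=O)OC[C@@]1(C)CCC[C@]2(C)[C@@H](CC[Zn]I)C(C)=CC[C@@H]12 | intermediate (not isolated)
29 | sodium (Z)-3-iodobut-2-enoate | C/C(I)=C/C(=O)[O-].[Na+] | intermediate (not isolated)
30 | (13Z)-19-[(Z)-2-methylbut-2-enoyloxy]labda-7,13-dien-15-oic acid | C/C=C(/C)C(=O)OC[C@@]1(C)CCC[C@]2(C)[C@@H](CC/C(C)=C\C(=O)O)C(C)=CC[C@@H]12 | target

**Step count**
Total: 16 steps. Longest linear sequence: 15 steps (steps 1–14 and 16).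

**Steps most likely to fail**

1. Step 6 (Proposed new method). Three things may go wrong: loss of control over the ring fusion (ring closure through the Michael adduct that is cis to the iodomethyl group), a second conjugate addition at C9 in place of the alkylation, and O-alkylation of the enolate. Fallback with known chemistry, setting out from 12 and 11 and returning at 14: 12 is converted with Me3SiOTf and Et3N into its silyl enol ether, methyl 2-methyl-3-(trimethylsilyloxy)but-2-enoate F1. A TiCl4-promoted Mukaiyama–Michael addition of F1 to dienone 11 (CH2Cl2, −78 °C) should give, after aqueous work-up, adduct 13 as an isolated compound; this addition is under kinetic control, anti to the iodomethyl group, and no base is present that could trigger reversal or a second conjugate addition. Ring A is then closed in a separate enolate alkylation with KN(SiMe3)2 in THF (−78 → 0 °C) to give 14.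

2. Step 11. The [3,3] shift onto the β face of C9, next to quaternary C10, may be slow, and acid-promoted dehydration of the allylic alcohol to a diene may compete. Fallback setting out from 18 and returning at 21: 18 is converted with phenyl isocyanate into its 7β N-phenylcarbamate F2. Carbamate-directed syn-SN2′ cuprate substitution (MeLi, then CuI, then CH2=CHLi, THF, −78 → 25 °C) should deliver a vinyl group to the β face of C9 and give methyl 9β-vinyl-4α,8,10β-trimethyl-5α-decal-7-ene-4β-carboxylate F3. Hydroboration of the vinyl group with 9-BBN and oxidation (NaOH, H2O2) gives methyl 12-hydroxy-13,14,15,16-tetranorlabd-7-en-19-oate F4, and LiAlH4 reduction of the ester gives 21.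

3. Step 14. The angeloyl group may isomerise to the tigloyl group during acyl transfer, or acylation of the neopentyl alcohol may stay incomplete. Fallback setting out from 22 and returning at 25: 22 is esterified with 2-[bis(2,2,2-trifluoroethoxy)phosphoryl]propanoic acid (DCC, DMAP, CH2Cl2), a saturated acid that cannot isomerise, to give the phosphonate ester 12-iodo-13,14,15,16-tetranorlabd-7-en-19-yl 2-[bis(2,2,2-trifluoroethoxy)phosphoryl]propanoate F5. Still–Gennari olefination of F5 with acetaldehyde (KN(SiMe3)2, 18-crown-6, THF, −78 °C) then builds the (Z)-2-methylbut-2-enoate in place and gives 25.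

Further compounds
F1 | step 6 | methyl 2-methyl-3-(trimethylsilyloxy)but-2-enoate | COC(=O)C(C)=C(C)O[Si](C)(C)C
F2 | step 11 | methyl 4α,8,10β-trimethyl-7β-(N-phenylcarbamoyloxy)-5α-decal-8-ene-4β-carboxylate | COC(=O)[C@@]1(C)CCC[C@]2(C)C=C(C)[C@@H](OC(=O)Nc3ccccc3)C[C@@H]12
F3 | step 11 | methyl 9β-vinyl-4α,8,10β-trimethyl-5α-decal-7-ene-4β-carboxylate | COC(=O)[C@@]1(C)CCC[C@]2(C)[C@@H](C=C)C(C)=CC[C@@H]12
F4 | step 11 | methyl 12-hydroxy-13,14,15,16-tetranorlabd-7-en-19-oate | COC(=O)[C@@]1(C)CCC[C@]2(C)[C@@H](CCO)C(C)=CC[C@@H]12
F5 | step 14 | 12-iodo-13,14,15,16-tetranorlabd-7-en-19-yl 2-[bis(2,2,2-trifluoroethoxy)phosphoryl]propanoate | CC(C(=O)OC[C@@]1(C)CCC[C@]2(C)[C@@H](CCI)C(C)=CC[C@@H]12)P(=O)(OCC(F)(F)F)OCC(F)(F)F
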